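The loading ratio of the two flasks is 10.0, and your quick number turns on how much of it the rate keeps while precatalyst catches up.

    starting material + free catalyst → catalyst intermediate A (k1 = 8.7 /M/h)
    catalyst intermediate A → catalyst intermediate B (k2 = 71 /h)
    catalyst intermediate B ⇌ free catalyst + product (K3 = 39 M, k3 = 76 /h)
    precatalyst ⇌ free catalyst (K4 = 1.8, k4 = 0.040 /h)

starting material 2.1 M; precatalyst 0.1 mol%

1. the form that holds most of the catalyst when 50% of the starting material are converted (catalyst intermediate B / catalyst intermediate A / free catalyst / precatalyst)
2. its share of the catalyst then
3. factor on the rate of making product when 50% of the starting material are converted if precatalyst is charged twice over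
4. factor on the rate when 50% of the starting material are converted if precatalyst is charged at 1 mol% instead

Start with the shares of the charge at 50% conversion. Assume that precatalyst has caught up and that the intermediates are steady. Per unit of free catalyst you then have:

catalyst intermediate A: 0.129
catalyst intermediate B: 0.147
precatalyst: 0.556

The free share, the fraction of the charged catalyst standing as free catalyst, is 54.6%.

With free catalyst steady, starting material falls pseudo-first-order. The 0.1 mol% flask then needs 2.89 d to reach 50%. That is longer than the relaxation half-life of 0.464 d, so the assumption stands there.

The 1 mol% flask would need 0.289 d, which is shorter than that half-life, so the assumption fails there. Go round again. Relaxation has a mean time of 0.670 d, which is one over the sum of the forward and back constants of the precatalyst equilibrium. The time lost to activation is that mean time multiplied by the attained fraction of the final free catalyst. Put each attained fraction back in: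

round one: 0.351
round two: 0.543
round three: 0.623

I commit to a factor of 6.23, and the rounds are still climbing. At twice the loading, one pass gives 1.92.

The forecast says free catalyst at 54.7%, with factors 1.94 and 6.7, noting that “activation takes about 18 h”. Its ratio is higher than mine.

The run gives free catalyst at 54.8%, with factors 1.92 and 6.67. Precatalyst, outside the working round, holds 30.1%, and free catalyst is the largest form in the round, its resting state. Now use the free share again, at 70 percent conversion in the 0.1 mol% flask:

free share: 57.4%
rate against 50%: 0.631

The run reads 0.63 at 5.84 d.

The rate constants were chosen freely; no experiment stands behind them.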